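## The problem

Target 33 is a bicyclo[3.3.1]nonane-2,4,9-trione of the type B polyprenylated acylphloroglucinol family. Positions are numbered C1–C9 as in the bicycle for every compound of this proposal: ring A is C1–C2–C3–C4–C5–C9 (the enolised 2,4-dione with the 3-hydroxybenzoyl group on C3) and ring B is C1–C8–C7–C6–C5–C9 (a cyclohexanone whose carbonyl is the bridge C9). Four stereocentres have to be set: the quaternary bridgeheads C1 and C5 with one prenyl group each, the quaternary C8 with a methyl and a 4-methylpent-3-enyl group, and the tertiary C7, whose prenyl group lies on the same face of ring B as the C2–C3–C4 bridge (endo) and trans to the C8 methyl. C1 and C8 are vicinal quaternary carbons, the most congested bond of the molecule. Only C7 needs an external source of chirality: a C7 substituent can steer a conjugate addition at C8, the C7/C8 pair can steer an alkylation at C1, and C5 follows from C1 because a three-atom bridge can only span one face of ring B. Five trisubstituted alkenes exclude hydrogenation, strong acid and an excess of electrophilic or radical reagents; the 1,3-dicarbonyl units with quaternary α-carbons are open to retro-Claisen cleavage; the enolised trione and the phenol are best unmasked last. The key step is possible because the C2–C3–C4 bridge, attached to C1, is a bromo-ynone at the right oxidation level: the C9 ketone supplies an enol silane whose carbon C5 can bond to the alkyne carbon C4, and the bromine left on C4 is a placeholder for the enol oxygen.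

## Retrosynthesis

**Unmasking and the C3–aroyl bond.** Target 33 is traced to its O-methyl, O-silyl derivative 31, from which one basic hydrolysis should release the C4 enol (through the phenol 32) and the phenol. Compound 31 is cut between C3 and the aroyl carbonyl into the bicyclic vinylogous ester 26 and the acid chloride 29, which comes in two steps from 3-hydroxybenzoic acid 27 through the bis-silyl compound 28. Carrying the aroyl group from the start would put an acidic, chelating triketone into every base- and metal-mediated step. In 26 both bridgeheads are quaternary and C3–H is the only acidic position, so the forward step asks only for a hindered amide base and an acyl chloride. The precursor is simpler by the whole aryl ketone.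

**The C4–O bond.** Compound 26 is cut at C4–O to the β-bromo enone 25. A halogen is preferred to oxygen at C4 at this stage because it can sit on an alkyne carbon before ring A exists. The alternative, a C4–H enone, would need a separate oxidation next to five alkenes. The forward reaction is an addition–elimination by an alkoxide.

**The C4–C5 bond (key disconnection).** Cutting C4–C5 of 25 opens ring A and leads to the monocyclic enol silane 24, in which C1 carries a prenyl group and the 3-bromopropynoyl unit. The bond is cut at C5 and not at C1 because C5 is flanked by a methylene group, whereas C1 sits next to the quaternary C8; the harder centre is built earlier by enolate chemistry. The precursor has one ring and one stereocentre fewer. The forward reaction must close ring A in the 6-endo mode and must prefer the enol silane to the prenyl alkenes.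

**Adjusting ring B for the closure.** Compound 24 is traced through bromine-for-silicon exchange to the alkynylsilane 23, through enol silane formation to the ketone 22, and through cutting the C5–prenyl bond to the diketone 20 and prenyl bromide 18. Regiochemistry is not in question because C1 is quaternary, so C5 is the only enolisable α-carbon of the C9 ketone. The silyl group on the alkyne is kept until this point because a bromoalkyne would not survive the amide base of the C5 alkylation.

**The C1–prenyl bond.** Compound 20 is cut at C1–prenyl to the β-diketone 17 and 18. Introducing the prenyl group after the acyl group uses the one acidic position of a 1,3-diketone; the reverse order would need a tetrasubstituted ketone enolate next to C8. The forward alkylation has to occur at carbon and on the face trans to the C7 prenyl group; the pseudoaxial homoprenyl group on C8 shields the other face.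

**The C8–methyl and C1–C2 bonds.** Compound 17 is traced through its carbinol 16 to the enone 13, the ynal 14 and a methyl nucleophile. One operation makes the quaternary C8 and attaches the three-carbon bridge. The methyl group is added last at C8 because the group added to a 3,4-disubstituted cyclohexenone enters trans to the C4 substituent, and the target has methyl trans to the C7 prenyl.

**The C8–homoprenyl bond.** Enone 13 is traced to the enol silane 12, and 12 to the enone 9 and the Grignard reagent 11 made from the bromide 10. Conjugate addition with silyl trapping followed by dehydrogenation restores the enone regiospecifically. The stereocentre formed at C8 is transient.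

**Ring B and C7.** Enone 9 is cut at C1=C8 (aldol condensation) and at C6–C7 (Michael addition) into the keto aldehyde 7, and 7 into the aldehyde 5 and methyl vinyl ketone 6. This makes C7, the only centre that needs a chiral reagent, by an enamine-catalysed addition with a small amount of a diarylprolinol ether. Desymmetrising a 4-substituted cyclohexanone with a stoichiometric chiral base would need more steps. Aldehyde 5 comes from the alcohol 1 and the vinyl ether 2 by a Claisen rearrangement through 3 and 4.

## Roads not taken

**Alternative 1:** The cut removes the C3–aroyl and C4–O bonds together. In the forward sense the C4-unsubstituted bicyclic enone A1 (the debromo analogue of 25) would react with the nitrile oxide A3, released by base from the hydroximoyl chloride A2, to give the cis-fused isoxazoline A4. N–O cleavage, imine hydrolysis, oxidation of the C4 carbinol and desilylation would follow.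

- Merits: the aryl ketone carbon and the C4 oxygen arrive in one step, and the regiochemistry normal for enones (oxygen to the β-carbon) is the one required. No strong base is needed late. A1 needs no halogen, so the alkyne bromination, a chemoselectivity risk of the chosen plan, disappears; in this respect the road is better.
- Weak points: C4 of A1 is a neopentyl-type carbon of a cis-disubstituted enone and should be a slow dipolarophile. A3 can then dimerise or add to one of the five trisubstituted alkenes. The N–O bond must be cleaved without hydrogenation, and C4 must still be oxidised; this makes four steps after the cycloaddition against three after the ring closure in the chosen plan.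
- Comparison: the chosen plan sets against the lost atom economy that each endgame step (alkoxide exchange, C3 metalation–acylation, hydrolysis) is an established operation on this ring system, and that C4 is at the right oxidation level as soon as bromide is exchanged.

**Alternative 2:** The cuts are C5–C6 (ring B, closed last) and before it C1–C8 (dearomative Claisen rearrangement of an O-allylated acylphloroglucinol). In the key step zerovalent palladium, for example Pd(PPh3)4, would ionise the allylic carbonate of the enolised triketone A5, and C5 would attack a terminus of the 2-substituted π-allyl unit, closing ring B to the 7-methylene trione A6.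

- Merits: the aroyl group and all three ring A oxygens are present from the aromatic starting material, so neither late C3 acylation nor C4 adjustment is needed. The route is convergent and on paper shorter than the chosen one. Hydroboration of the C7 methylene from the open exo face would place the new C7 substituent endo, as the target requires.
- Weak points: the vicinal quaternary centres C1 and C8 of A5 must be formed in the Claisen step with relative and absolute control, which needs a geometrically pure trisubstituted allyl ether and an enantioselective variant. O-Allylation of the vinylogous acid can compete in the palladium step. The C7 prenyl group must then be built from the methylene group by hydroboration and cross-coupling in the presence of four trisubstituted alkenes and an enolised triketone that consumes hydride.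
- Comparison: this road is better in step count and in having the acyl group in place early. The chosen plan sets against it stereocontrol that is relayed centre by centre (C7 to C8 to C1 to C5) from one catalytic enantioselective step, with every carbon substituent in place before the ring closure.

**Alternative 3:** The cut is C1–C8, made while ring A is a cyclohexa-1,4-diene bis(methyl enol ether). In the forward step TMSOTf would open the trisubstituted epoxide of A7 at its tertiary carbon (future C8) with one of the two diastereotopic enol ethers, giving the bicyclic C7 alcohol A8.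

- Merits: one step closes ring B and sets C8 (by inversion), C1 and C5 (by desymmetrisation) from a single epoxide stereocentre pair. Absolute control by catalytic asymmetric epoxidation is at least as reliable as the organocatalytic step of the chosen plan, and the quaternary C8 is made in the ring-forming event; in these respects this road is as good or better.
- Weak points for this target: A8 has oxygen where C7 needs a prenyl group with the endo configuration, so a C–C bond must be made with stereocontrol at a secondary carbon next to the quaternary C8, where radical or displacement routes favour the exo isomer. C2 is a methylene group that must be oxidised beside prenyl groups. The C1 prenyl group must be introduced at the bridgehead next to C8, and the aroyl group is still missing; the sequence after the key step would be long.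
- Comparison: the chosen plan sets against the elegant desymmetrisation that its ring closure starts from a compound carrying all four side chains, and needs three steps to finish.

Key step: step 12

## Route

Remark: positions are numbered C1–C9 as in the bicyclic target throughout, and 33 is taken as the equilibrating enol tautomers, of which the C2-keto/C4-enol form is drawn.

Step 1
Reactants: 1 2-methylbut-3-en-2-ol; 2 ethyl vinyl ether
Product: 5 5-methylhex-4-enal, via mixed acetal 3 (not isolated), via allyl vinyl ether 4 (not isolated)
Conditions: H3PO4 (cat.), excess 2, sealed vessel, 150 °C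
Reagents that add atoms: none
Why: Acid-catalysed acetal exchange and loss of ethanol give the tertiary allyl vinyl ether, which undergoes the Claisen rearrangement (Saucy–Marbet variant) to the γ,δ-unsaturated aldehyde; no stereocentre is formed.

Step 2
Reactants: 5 5-methylhex-4-enal; 6 methyl vinyl ketone
Product: 7 (R)-2-(3-methylbut-2-en-1-yl)-5-oxohexanal
Conditions: (R)-2-(methoxydiphenylmethyl)pyrrolidine (5 mol%), ethyl 3,4-dihydroxybenzoate (20 mol%), neat, 4 °C
Reagents that add atoms: none
Why: Enamine-catalysed Michael addition of an aldehyde to an enone; the E-enamine of 5 is shielded on one face by the diphenyl(methoxy)methyl group of the (R)-catalyst, so the enone adds to the open face and the future C7 centre should form as R, while the catechol co-catalyst activates the enone by hydrogen bonding.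

Step 3
Reactants: 7 (R)-2-(3-methylbut-2-en-1-yl)-5-oxohexanal
Product: 9 (R)-4-(3-methylbut-2-en-1-yl)cyclohex-2-en-1-one, via aldol 8 (not isolated)
Conditions: LiOH, i-PrOH, rt
Reagents that add atoms: none
Why: Intramolecular aldol condensation of the methyl ketone onto the aldehyde (the ring-closing half of a Robinson annulation); mild base and fast dehydration should preserve the aldehyde α-stereocentre, which becomes the γ-carbon C7 of the enone.

Step 4
Reactants: 9 (R)-4-(3-methylbut-2-en-1-yl)cyclohex-2-en-1-one; 10 5-bromo-2-methylpent-2-ene
Product: 12 trans-(3R,4R)-3-(4-methylpent-3-en-1-yl)-4-(3-methylbut-2-en-1-yl)-1-(trimethylsilyloxy)cyclohex-1-ene, via Grignard reagent 11 (not isolated)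
Conditions: 10, Mg, THF, rt; then CuBr·SMe2 (10 mol%), TMSCl, 9, THF, −78 °C; Et3N, non-aqueous work-up
Reagents that add atoms: chlorotrimethylsilane, C[Si](C)(C)Cl
Why: Copper-catalysed conjugate addition of a Grignard reagent accelerated by TMSCl; the homoprenyl group should enter trans to the C7 prenyl group (a centre erased in step 5), and silyl trapping fixes the enolate as the C1=C9 enol silane.

Step 5
Reactants: 12 trans-(3R,4R)-3-(4-methylpent-3-en-1-yl)-4-(3-methylbut-2-en-1-yl)-1-(trimethylsilyloxy)cyclohex-1-ene
Product: 13 (R)-3-(4-methylpent-3-en-1-yl)-4-(3-methylbut-2-en-1-yl)cyclohex-2-en-1-one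
Conditions: Pd(OAc)2 (1.05 equiv), MeCN, rt
Reagents that add atoms: none
Why: Saegusa–Ito oxidation: divalent palladium forms the C1 palladium enolate from the enol silane and β-hydride elimination of the C8 hydrogen gives the C1=C8 enone regiospecifically, leaving zerovalent palladium; C7 is not touched.

Step 6
Reactants: 13 (R)-3-(4-methylpent-3-en-1-yl)-4-(3-methylbut-2-en-1-yl)cyclohex-2-en-1-one; 14 3-(trimethylsilyl)prop-2-ynal
Product: 16 (3S,4R)-2-[1-hydroxy-3-(trimethylsilyl)prop-2-yn-1-yl]-3-methyl-4-(3-methylbut-2-en-1-yl)-3-(4-methylpent-3-en-1-yl)cyclohexan-1-one (epimers at C1 and the carbinol carbon), via magnesium enolate 15 (not isolated)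
Conditions: MeMgBr, CuBr·SMe2 (10 mol%), THF, −20 to 0 °C; then 14, −78 °C; aq. NH4Cl
Reagents that add atoms: methylmagnesium bromide, C[Mg]Br
Why: Copper-catalysed conjugate addition to a β,β-disubstituted enone followed by aldol trapping of the magnesium enolate; allylic strain with the C8 side chain holds the C7 prenyl group pseudoaxial and the methyl group should add to the opposite face, giving the quaternary C8 with methyl trans to the C7 prenyl, while the C1 and carbinol centres are not controlled and are erased in step 7 (oxidation, enolisable C1).

Step 7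
Reactants: 16 aldol adduct (epimer mixture)
Product: 17 (3S,4R)-3-methyl-4-(3-methylbut-2-en-1-yl)-3-(4-methylpent-3-en-1-yl)-2-[3-(trimethylsilyl)prop-2-ynoyl]cyclohexan-1-one (C1 epimers and enol)
Conditions: Dess–Martin periodinane, NaHCO3, CH2Cl2, 0 °C to rt
Reagents that add atoms: none
Why: Dess–Martin oxidation of the propargylic alcohol to the ynone under buffered, non-acidic conditions that leave the alkenes and the alkynylsilane alone; the carbinol epimers converge to one β-diketone.

Step 8
Reactants: 17 β-diketone; 18 prenyl bromide
Product: 20 (2S,3S,4R)-3-methyl-2,4-bis(3-methylbut-2-en-1-yl)-3-(4-methylpent-3-en-1-yl)-2-[3-(trimethylsilyl)prop-2-ynoyl]cyclohexan-1-one, via sodium enolate 19 (not isolated)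
Conditions: NaH, THF, 0 °C; then 18, 0 °C to rt
Reagents that add atoms: none
Why: C-alkylation of a β-diketone enolate with an allylic bromide (soft electrophile, tight sodium ion pair in THF); in the favoured half-chair the C7 prenyl group is equatorial and the C8 homoprenyl group pseudoaxial, so prenyl bromide should approach C1 from the opposite face, trans to the C7 prenyl group and cis to the C8 methyl, as known for C1 allylation of related C8-quaternary β-dicarbonyl cyclohexanones.

Step 9
Reactants: 20 C1-prenyl diketone; 18 prenyl bromide
Product: 22 (2S,3S,4S)-3-methyl-2,4,6-tris(3-methylbut-2-en-1-yl)-3-(4-methylpent-3-en-1-yl)-2-[3-(trimethylsilyl)prop-2-ynoyl]cyclohexan-1-one (C5 epimers), via lithium enolate 21 (not isolated)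
Conditions: LiN(i-Pr)2, THF, −78 °C; then 18, DMPU, −78 to −40 °C
Reagents that add atoms: none
Why: Kinetic enolate alkylation; C5 is the only enolisable α-carbon because C1 is quaternary and the ynone has no α-hydrogen, and the C5 configuration is irrelevant because C5 becomes trigonal in step 10.

Step 10
Reactants: 22 C5-prenyl diketone (C5 epimers)
Product: 23 1-[(1S,5S,6S)-2-(tert-butyldimethylsilyloxy)-6-methyl-1,3,5-tris(3-methylbut-2-en-1-yl)-6-(4-methylpent-3-en-1-yl)cyclohex-2-en-1-yl]-3-(trimethylsilyl)prop-2-yn-1-one
Conditions: TBSOTf, Et3N, CH2Cl2, 0 °C to rt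
Reagents that add atoms: tert-butyldimethylsilyl trifluoromethanesulfonate, CC(C)(C)[Si](C)(C)OS(=O)(=O)C(F)(F)F
Why: Soft enolisation (O-silylation of the C9 carbonyl, then deprotonation at C5 by the amine) gives the only possible enol silane, C5=C9, and both C5 epimers converge.

Step 11
Reactants: 23 alkynylsilane enol silane
Product: 24 3-bromo-1-[(1S,5S,6S)-2-(tert-butyldimethylsilyloxy)-6-methyl-1,3,5-tris(3-methylbut-2-en-1-yl)-6-(4-methylpent-3-en-1-yl)cyclohex-2-en-1-yl]prop-2-yn-1-one
Conditions: NBS, AgNO3 (20 mol%), acetone, 0 °C, dark
Reagents that add atoms: N-bromosuccinimide, O=C1CCC(=O)N1Br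
Why: Silver-mediated desilylative bromination of an alkynylsilane through a silver acetylide, a fast process at 0 °C; N-halosuccinimide and AgNO3 halogenation of terminal alkynes is known to spare tert-butyldimethylsilyl enol ethers, and the same is expected for the slower desilylative variant.

Step 12
Reactants: 24 bromo-ynone enol silane
Product: 25 (1R,5R,7S,8S)-4-bromo-8-methyl-1,5,7-tris(3-methylbut-2-en-1-yl)-8-(4-methylpent-3-en-1-yl)bicyclo[3.3.1]non-3-ene-2,9-dione
Conditions: (Ph3P)AuNTf2 (5 mol%), acetone (undried), rt
Reagents that add atoms: none
Why: Monovalent gold binds the alkyne of the bromo-ynone and the enol silane carbon C5 adds anti to the metal at C4, the β-carbon that carries bromine; the silyloxocarbenium ion at C9 then loses its silyl group to adventitious water and the vinylgold at C3 is protonated, giving the β-bromo enone and returning the catalyst. The closest known reaction type is the gold-catalysed Conia-ene-type carbocyclisation of cyclic silyl enol ethers onto 1-haloalkynes, which gives bicyclo[3.3.1]nonenones. Ring A (C4, C3, C2, C1, C9, C5) closes in the 6-endo-dig mode; the 5-exo-dig path would need attack at the α-carbon C3, against the polarisation of the ynone. The new stereocentre C5 is controlled by C1: the ynone is anchored on C1 and can reach C5 only across the face of ring B that it occupies, so the C4–C5 bond must form cis to the C1–C2 bond. The step needs chemoselectivity for the enol silane over the five trisubstituted alkenes, above all the C1 prenyl group that stands 1,6 to the alkyne, and this rests on the far higher nucleophilicity of the enol silane and the electron-poor character of the ynone. It also needs the ynone pseudoaxial on the face that carries the C7 prenyl group, which ring B can meet by taking the boat-like shape known for bicyclo[3.3.1]nonanes with an endo C7 substituent. Bromine on C4 serves later as the leaving group that brings C4 to the ketone oxidation level.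

Step 13
Reactants: 25 β-bromo enone
Product: 26 (1R,5S,7S,8S)-4-methoxy-8-methyl-1,5,7-tris(3-methylbut-2-en-1-yl)-8-(4-methylpent-3-en-1-yl)bicyclo[3.3.1]non-3-ene-2,9-dione
Conditions: NaOMe, MeOH, 0 °C to rt
Reagents that add atoms: sodium methoxide, C[O-].[Na+]
Why: Addition–elimination at the β-carbon of a β-halo enone (conjugate addition of methoxide at C4, loss of bromide) gives the vinylogous ester; the flanking quaternary carbons shield C9 and C2 against retro-Claisen attack, and no stereocentre changes.

Step 14
Reactants: 27 3-hydroxybenzoic acid
Product: 28 tert-butyldimethylsilyl 3-(tert-butyldimethylsilyloxy)benzoate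
Conditions: TBSCl (2.4 equiv), imidazole, DMF, rt
Reagents that add atoms: tert-butyldimethylsilyl chloride, CC(C)(C)[Si](C)(C)Cl
Why: Imidazole-promoted silylation of both the phenol and the carboxylic acid; the silyl ester is the activated form used in step 15.

Step 15
Reactants: 28 bis-silyl compound
Product: 29 3-(tert-butyldimethylsilyloxy)benzoyl chloride
Conditions: (COCl)2, DMF (cat.), CH2Cl2, 0 °C to rt; used crude
Reagents that add atoms: oxalyl chloride, O=C(Cl)C(=O)Cl
Why: Silyl esters are converted into acid chlorides by the chloroiminium (Vilsmeier-type) reagent under neutral conditions, releasing the silyl chloride instead of HCl, so the aryl silyl ether should survive.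

Step 16
Reactants: 26 vinylogous ester; 29 3-(tert-butyldimethylsilyloxy)benzoyl chloride
Product: 31 (1S,5S,7S,8S)-3-[3-(tert-butyldimethylsilyloxy)benzoyl]-4-methoxy-8-methyl-1,5,7-tris(3-methylbut-2-en-1-yl)-8-(4-methylpent-3-en-1-yl)bicyclo[3.3.1]non-3-ene-2,9-dione, via vinyllithium 30 (not isolated)
Conditions: lithium 2,2,6,6-tetramethylpiperidide (from the amine and n-BuLi), THF, −78 °C; then 29, −78 to −40 °C
Reagents that add atoms: none
Why: Directed vinylic deprotonation at C3 of the vinylogous ester (the only acidic C–H, both bridgeheads being quaternary) and acylation of the vinyllithium with the acid chloride, a known way to place the C3 acyl group of type B bicyclic triones; the stereocentres are untouched.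

Step 17
Reactants: 31 protected target
Product: 33 (1S,5S,7S,8S)-4-hydroxy-3-(3-hydroxybenzoyl)-8-methyl-1,5,7-tris(3-methylbut-2-en-1-yl)-8-(4-methylpent-3-en-1-yl)bicyclo[3.3.1]non-3-ene-2,9-dione, via phenol methyl ether 32 (not isolated)
Conditions: LiOH, dioxane/H2O, 90 °C; then dilute aq. HCl to pH 3
Reagents that add atoms: lithium hydroxide, [Li+].[OH-]
Why: Hydroxide first cleaves the aryl silyl ether at silicon and then hydrolyses the vinylogous methyl ester by addition–elimination at C4 (vinylogous saponification, known for O-methyl ethers of type B bicyclic triones); the product is held as a stable trione enolate until mild acidification, which avoids acid-induced cyclisation of prenyl groups onto the enol.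

## Compound list

1 | 2-methylbut-3-en-2-ol | CC(C)(O)C=C | starting material
2 | ethyl vinyl ether | CCOC=C | starting material
3 | 3-(1-ethoxyethoxy)-3-methylbut-1-ene (mixed acetal, not isolated) | CCOC(C)OC(C)(C)C=C | intermediate
4 | 3-methyl-3-(vinyloxy)but-1-ene (allyl vinyl ether, not isolated) | C=COC(C)(C)C=C | intermediate
5 | 5-methylhex-4-enal | CC(C)=CCCC=O | intermediate
6 | methyl vinyl ketone (but-3-en-2-one) | CC(=O)C=C | starting material
7 | (R)-2-(3-methylbut-2-en-1-yl)-5-oxohexanal | O=C[C@@H](CC=C(C)C)CCC(C)=O | intermediate
8 | (4R)-3-hydroxy-4-(3-methylbut-2-en-1-yl)cyclohexan-1-one (carbinol epimers, not isolated) | O=C1CC(O)[C@@H](CC=C(C)C)CC1 | intermediate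
9 | (R)-4-(3-methylbut-2-en-1-yl)cyclohex-2-en-1-one | O=C1C=C[C@@H](CC=C(C)C)CC1 | intermediate
10 | 5-bromo-2-methylpent-2-ene | CC(C)=CCCBr | starting material
11 | (4-methylpent-3-en-1-yl)magnesium bromide (not isolated) | CC(C)=CCC[Mg]Br | intermediate
12 | trans-(3R,4R)-3-(4-methylpent-3-en-1-yl)-4-(3-methylbut-2-en-1-yl)-1-(trimethylsilyloxy)cyclohex-1-ene | C[Si](C)(C)OC1=C[C@H](CCC=C(C)C)[C@@H](CC=C(C)C)CC1 | intermediate
13 | (R)-3-(4-methylpent-3-en-1-yl)-4-(3-methylbut-2-en-1-yl)cyclohex-2-en-1-one | CC(C)=CCCC1=CC(=O)CC[C@@H]1CC=C(C)C | intermediate
14 | 3-(trimethylsilyl)prop-2-ynal | C[Si](C)(C)C#CC=O | starting material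
15 | bromomagnesium C1=C9 enolate from methyl addition to 13, C8 methyl trans to C7 prenyl (not isolated) | CC(C)=CCC[C@@]1(C)[C@@H](CC=C(C)C)CCC(O[Mg]Br)=C1 | intermediate
16 | (3S,4R)-2-[1-hydroxy-3-(trimethylsilyl)prop-2-yn-1-yl]-3-methyl-4-(3-methylbut-2-en-1-yl)-3-(4-methylpent-3-en-1-yl)cyclohexan-1-one (epimers at C1 and the carbinol carbon) | CC(C)=CCC[C@@]1(C)[C@@H](CC=C(C)C)CCC(=O)C1C(O)C#C[Si](C)(C)C | intermediate
17 | (3S,4R)-3-methyl-4-(3-methylbut-2-en-1-yl)-3-(4-methylpent-3-en-1-yl)-2-[3-(trimethylsilyl)prop-2-ynoyl]cyclohexan-1-one (C1 epimers and enol) | CC(C)=CCC[C@@]1(C)[C@@H](CC=C(C)C)CCC(=O)C1C(=O)C#C[Si](C)(C)C | intermediate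
18 | prenyl bromide (1-bromo-3-methylbut-2-ene) | CC(C)=CCBr | starting material
19 | sodium enolate of 17 (not isolated) | CC(C)=CCC[C@@]1(C)[C@@H](CC=C(C)C)CCC(O[Na])=C1C(=O)C#C[Si](C)(C)C | intermediate
20 | (2S,3S,4R)-3-methyl-2,4-bis(3-methylbut-2-en-1-yl)-3-(4-methylpent-3-en-1-yl)-2-[3-(trimethylsilyl)prop-2-ynoyl]cyclohexan-1-one (C1 prenyl trans to C7 prenyl) | CC(C)=CCC[C@@]1(C)[C@@H](CC=C(C)C)CCC(=O)[C@@]1(CC=C(C)C)C(=O)C#C[Si](C)(C)C | intermediate
21 | lithium C5=C9 enolate of 20 (not isolated) | CC(C)=CCC[C@@]1(C)[C@@H](CC=C(C)C)CC=C(O[Li])[C@@]1(CC=C(C)C)C(=O)C#C[Si](C)(C)C | intermediate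
22 | (2S,3S,4S)-3-methyl-2,4,6-tris(3-methylbut-2-en-1-yl)-3-(4-methylpent-3-en-1-yl)-2-[3-(trimethylsilyl)prop-2-ynoyl]cyclohexan-1-one (C5 epimers) | CC(C)=CCC[C@@]1(C)[C@@H](CC=C(C)C)CC(CC=C(C)C)C(=O)[C@@]1(CC=C(C)C)C(=O)C#C[Si](C)(C)C | intermediate
23 | 1-[(1S,5S,6S)-2-(tert-butyldimethylsilyloxy)-6-methyl-1,3,5-tris(3-methylbut-2-en-1-yl)-6-(4-methylpent-3-en-1-yl)cyclohex-2-en-1-yl]-3-(trimethylsilyl)prop-2-yn-1-one | CC(C)=CCC[C@@]1(C)[C@@H](CC=C(C)C)CC(CC=C(C)C)=C(O[Si](C)(C)C(C)(C)C)[C@@]1(CC=C(C)C)C(=O)C#C[Si](C)(C)C | intermediate
24 | 3-bromo-1-[(1S,5S,6S)-2-(tert-butyldimethylsilyloxy)-6-methyl-1,3,5-tris(3-methylbut-2-en-1-yl)-6-(4-methylpent-3-en-1-yl)cyclohex-2-en-1-yl]prop-2-yn-1-one | CC(C)=CCC[C@@]1(C)[C@@H](CC=C(C)C)CC(CC=C(C)C)=C(O[Si](C)(C)C(C)(C)C)[C@@]1(CC=C(C)C)C(=O)C#CBr | intermediate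
25 | (1R,5R,7S,8S)-4-bromo-8-methyl-1,5,7-tris(3-methylbut-2-en-1-yl)-8-(4-methylpent-3-en-1-yl)bicyclo[3.3.1]non-3-ene-2,9-dione | CC(C)=CCC[C@@]1(C)[C@@H](CC=C(C)C)C[C@]2(CC=C(C)C)C(=O)[C@@]1(CC=C(C)C)C(=O)C=C2Br | intermediate
26 | (1R,5S,7S,8S)-4-methoxy-8-methyl-1,5,7-tris(3-methylbut-2-en-1-yl)-8-(4-methylpent-3-en-1-yl)bicyclo[3.3.1]non-3-ene-2,9-dione | CC(C)=CCC[C@@]1(C)[C@@H](CC=C(C)C)C[C@]2(CC=C(C)C)C(=O)[C@@]1(CC=C(C)C)C(=O)C=C2OC | intermediate
27 | 3-hydroxybenzoic acid | O=C(O)c1cccc(O)c1 | starting material
28 | tert-butyldimethylsilyl 3-(tert-butyldimethylsilyloxy)benzoate | CC(C)(C)[Si](C)(C)OC(=O)c1cccc(O[Si](C)(C)C(C)(C)C)c1 | intermediate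
29 | 3-(tert-butyldimethylsilyloxy)benzoyl chloride | CC(C)(C)[Si](C)(C)Oc1cccc(C(=O)Cl)c1 | intermediate
30 | C3-lithio derivative of 26 (not isolated) | CC(C)=CCC[C@@]1(C)[C@@H](CC=C(C)C)C[C@]2(CC=C(C)C)C(=O)[C@@]1(CC=C(C)C)C(=O)C([Li])=C2OC | intermediate
31 | (1S,5S,7S,8S)-3-[3-(tert-butyldimethylsilyloxy)benzoyl]-4-methoxy-8-methyl-1,5,7-tris(3-methylbut-2-en-1-yl)-8-(4-methylpent-3-en-1-yl)bicyclo[3.3.1]non-3-ene-2,9-dione | CC(C)=CCC[C@@]1(C)[C@@H](CC=C(C)C)C[C@]2(CC=C(C)C)C(=O)[C@@]1(CC=C(C)C)C(=O)C(C(=O)c1cccc(O[Si](C)(C)C(C)(C)C)c1)=C2OC | intermediate
32 | (1S,5S,7S,8S)-3-(3-hydroxybenzoyl)-4-methoxy-8-methyl-1,5,7-tris(3-methylbut-2-en-1-yl)-8-(4-methylpent-3-en-1-yl)bicyclo[3.3.1]non-3-ene-2,9-dione (not isolated) | CC(C)=CCC[C@@]1(C)[C@@H](CC=C(C)C)C[C@]2(CC=C(C)C)C(=O)[C@@]1(CC=C(C)C)C(=O)C(C(=O)c1cccc(O)c1)=C2OC | intermediate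
33 | (1S,5S,7S,8S)-4-hydroxy-3-(3-hydroxybenzoyl)-8-methyl-1,5,7-tris(3-methylbut-2-en-1-yl)-8-(4-methylpent-3-en-1-yl)bicyclo[3.3.1]non-3-ene-2,9-dione (CNP0406274.1) | CC(C)=CCC[C@@]1(C)[C@@H](CC=C(C)C)C[C@]2(CC=C(C)C)C(=O)[C@@]1(CC=C(C)C)C(=O)C(C(=O)c1cccc(O)c1)=C2O | target

## Step count and least certain steps

Total step count: 17 steps. Longest linear sequence: 15 steps (steps 1 to 13, then 16 and 17); steps 14 and 15 form the two-step side branch to 29.

**Step 12 (key step).** The most likely failure is that ring closure becomes slower than loss of the nucleophile. The reacting conformer must hold the ynone pseudoaxial on the face that also carries the C7 prenyl group, and the attacking carbon C5 is fully substituted. Protodesilylation of the enol silane, or capture of the gold-activated ynone by the C1 prenyl alkene in an enyne-type cyclisation, may then overtake C4–C5 bond formation. The fallback moves the C5 prenylation behind the ring closure; it sets out from 20 and comes back at 26. Soft enolisation of 20 (TBSOTf, Et3N) should give the C5-unsubstituted enol silane F1, and bromination with NBS and AgNO3 the C5-unsubstituted bromo-ynone F2. The same closure with (Ph3P)AuNTf2 then involves a less encumbered, trisubstituted enol silane and should give the C5–H bromo enone F3, and methoxide exchange the C5–H vinylogous ester F4. Bridgehead deprotonation of F4 at C5 with LiN(i-Pr)2 and alkylation with 18 returns to 26. Bridgehead prenylation of such vinylogous esters is established chemistry, and C3 metalation needs the stronger lithium 2,2,6,6-tetramethylpiperidide.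

**Step 8.** The most likely failure is O-prenylation of the enolate, because C1 is flanked by the quaternary C8 and carbon attack has to build a second quaternary centre. The facial preference, trans to the C7 prenyl group, is the less uncertain part. The fallback replaces the displacement by a Tsuji–Trost allylation; it sets out from 17 and comes back at 20. With Pd(PPh3)4 and methyl 3-methylbut-2-en-1-yl carbonate in THF, any O-allyl enol ether is re-ionised by zerovalent palladium and funnelled to the C-allylated product, and the stabilised enolate should attack the unsubstituted terminus of the π-prenyl complex. This fallback forms no compound outside the list (F0).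

**Step 11.** The most likely failure is electrophilic bromination of the enol silane at C5 by NBS in competition with the silver-mediated exchange at the alkyne, which would destroy the nucleophile of the key step. The fallback exchanges silicon for bromine before the enol silane exists; it sets out from 22 and comes back at 24. NBS and AgNO3 in acetone should convert 22 into the bromo-ynone diketone F5, and soft enolisation of F5 with TBSOTf and the poorly nucleophilic base i-Pr2NEt in CH2Cl2 at 0 °C gives 24.

**Step 9.** The most likely failure is attack on the ynone, either by the amide base or by the new C5 enolate (intramolecular conjugate addition), together with over-alkylation at C5. The fallback introduces the C5 prenyl group before the ynone is present; it sets out from 13 and comes back at 22. Kinetic deprotonation of 13 at C5 with LiN(i-Pr)2 and alkylation with 18 should give the C5-prenyl enone F6 (C5 epimers). Conjugate methyl addition (MeMgBr, CuBr·SMe2) with aldol trapping by 14 gives the carbinol F7, and Dess–Martin oxidation the C5-prenyl β-diketone F8. C1 prenylation of F8 (NaH, 18), as in step 8, arrives at 22.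

## Further compounds

F1 | step 12 | C5-unsubstituted analogue of 23 (C5=C9 tert-butyldimethylsilyl enol ether of 20) | CC(C)=CCC[C@@]1(C)[C@@H](CC=C(C)C)CC=C(O[Si](C)(C)C(C)(C)C)[C@@]1(CC=C(C)C)C(=O)C#C[Si](C)(C)C
F2 | step 12 | C5-unsubstituted analogue of 24 (bromo-ynone enol silane) | CC(C)=CCC[C@@]1(C)[C@@H](CC=C(C)C)CC=C(O[Si](C)(C)C(C)(C)C)[C@@]1(CC=C(C)C)C(=O)C#CBr
F3 | step 12 | C5–H analogue of 25 (4-bromo-8-methyl-1,7-bis(3-methylbut-2-en-1-yl)-8-(4-methylpent-3-en-1-yl)bicyclo[3.3.1]non-3-ene-2,9-dione) | CC(C)=CCC[C@@]1(C)[C@@H](CC=C(C)C)C[C@@H]2C(=O)[C@@]1(CC=C(C)C)C(=O)C=C2Br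
F4 | step 12 | C5–H analogue of 26 (4-methoxy-8-methyl-1,7-bis(3-methylbut-2-en-1-yl)-8-(4-methylpent-3-en-1-yl)bicyclo[3.3.1]non-3-ene-2,9-dione) | CC(C)=CCC[C@@]1(C)[C@@H](CC=C(C)C)C[C@@H]2C(=O)[C@@]1(CC=C(C)C)C(=O)C=C2OC
F0 | step 8 | none | none
F5 | step 11 | bromo-ynone analogue of 22 (2-(3-bromoprop-2-ynoyl)-3-methyl-2,4,6-tris(3-methylbut-2-en-1-yl)-3-(4-methylpent-3-en-1-yl)cyclohexan-1-one, C5 epimers) | CC(C)=CCC[C@@]1(C)[C@@H](CC=C(C)C)CC(CC=C(C)C)C(=O)[C@@]1(CC=C(C)C)C(=O)C#CBr
F6 | step 9 | (4S)-3-(4-methylpent-3-en-1-yl)-4,6-bis(3-methylbut-2-en-1-yl)cyclohex-2-en-1-one (C5 epimers) | CC(C)=CCCC1=CC(=O)C(CC=C(C)C)C[C@@H]1CC=C(C)C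
F7 | step 9 | C5-prenyl analogue of 16 (epimers at C1, C5 and the carbinol carbon) | CC(C)=CCC[C@@]1(C)[C@@H](CC=C(C)C)CC(CC=C(C)C)C(=O)C1C(O)C#C[Si](C)(C)C
F8 | step 9 | C5-prenyl analogue of 17 (epimers at C1 and C5) | CC(C)=CCC[C@@]1(C)[C@@H](CC=C(C)C)CC(CC=C(C)C)C(=O)C1C(=O)C#C[Si](C)(C)C
A1 | alternative 1 | 8-methyl-1,5,7-tris(3-methylbut-2-en-1-yl)-8-(4-methylpent-3-en-1-yl)bicyclo[3.3.1]non-3-ene-2,9-dione (C4–H enone, configured as 25) | CC(C)=CCC[C@@]1(C)[C@@H](CC=C(C)C)C[C@]2(CC=C(C)C)C(=O)[C@@]1(CC=C(C)C)C(=O)C=C2
A2 | alternative 1 | 3-(tert-butyldimethylsilyloxy)-N-hydroxybenzimidoyl chloride | CC(C)(C)[Si](C)(C)Oc1cccc(C(Cl)=NO)c1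
A3 | alternative 1 | 3-(tert-butyldimethylsilyloxy)benzonitrile oxide | CC(C)(C)[Si](C)(C)Oc1cccc(C#[N+][O-])c1
A4 | alternative 1 | isoxazoline cis-fused at C3–C4 of the bicyclic 2,9-dione, 3-aryl = 3-(tert-butyldimethylsilyloxy)phenyl | CC(C)=CCC[C@@]1(C)[C@@H](CC=C(C)C)C[C@]2(CC=C(C)C)C(=O)[C@@]1(CC=C(C)C)C(=O)[C@H]1C(c3cccc(O[Si](C)(C)C(C)(C)C)c3)=NO[C@H]12
A5 | alternative 2 | enolised 3-aroyl-1,5-diprenyl cyclohexanetrione with a C1 side chain C8(methyl)(4-methylpent-3-enyl)–C7(=CH2)–CH2OCO2Me | CC(C)=CCC[C@@](C)(C(=C)COC(=O)OC)[C@]1(CC=C(C)C)C(=O)C(C(=O)c2cccc(O[Si](C)(C)C(C)(C)C)c2)=C(O)C(CC=C(C)C)=C1O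
A6 | alternative 2 | 7-methylene bicyclo[3.3.1]nonane trione, aryl silyl ether | CC(C)=CCC[C@@]1(C)C(=C)C[C@]2(CC=C(C)C)C(=O)[C@@]1(CC=C(C)C)C(=O)C(C(=O)c1cccc(O[Si](C)(C)C(C)(C)C)c1)=C2O
A7 | alternative 3 | 1,5-dimethoxycyclohexa-1,4-diene with a quaternary C6 that carries a prenyl group and a 2,3-epoxy-3,7-dimethyloct-6-enyl chain | COC1=CCC=C(OC)C1(CC=C(C)C)C[C@H]1O[C@]1(C)CCC=C(C)C
A8 | alternative 3 | bicyclic C7-hydroxy C9-ketone with C4 methyl enol ether | CC(C)=CCC[C@@]1(C)[C@H](O)C[C@]2(CC=C(C)C)C(=O)[C@H]1CC=C2OC
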